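## Retrosynthetic overview

1. The target is opened at the C4=C3 methylene (Mannich on a C15 aldehyde), the O9 ester, and the α-methylene-γ-lactone. The lactone and 9-OH come from acid opening of an 8,9-epoxide by a C7 acrylate ester; O6 carries the angelate.
2. The epoxide comes from 6-OH-directed epoxidation of a C8=C9 alkene (C9 ketone → enol triflate → alkene). The acrylate comes from Mannich methylenation of a C7 acetate chain.
3. Key bond C7–C11: intermolecular Mukaiyama–Michael addition of the tert-butyl acetate ketene silyl acetal to a γ-lactone enone, anti to O6. The same donor makes C5–C4 earlier by Michael addition to (R)-carvone, and a formaldehyde aldol then sets the C10 quaternary centre.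
4. The γ-lactone enone comes from deconjugation, iodolactonisation and dehydroiodination, which place O6 cis to the C5 chain. This follows oxidative excision of carvone's isopropenyl group, used only as a stereocontrol element.
5. Ring order: the carbocycle is carvone's and is never broken; a temporary C15/O6 γ-lactone is formed and later reduced open; the C12/O8 α-methylene-γ-lactone is formed last.

Convention: elemane-type locants are used (ring C5–C10; C10 quaternary with CH3 and vinyl or its precursor; C5 bears chain C4–C15; C7 bears chain C11–C12 with C13); β is the ring face of the C10 vinyl group and of carvone's isopropenyl group, α the other face.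
Assumption: the 2-methylbutanoate centre in the given SMILES reads as R, so the R acid is used; it and angelic acid are taken as purchased enantiopure/Z-pure materials.

## Route

Step 1
Reactants: 1 tert-butyl acetate
Product: 2 1-tert-butoxy-1-(trimethylsilyloxy)ethene
Conditions: LiN(iPr)2, THF, −78 °C; Me3SiCl, DMPU, −78 °C → rt; distil
Reagents that add atoms: chlorotrimethylsilane, C[Si](C)(C)Cl
Why: O-silylation of the lithium ester enolate gives the ketene silyl acetal; the bulky tert-butoxy group suppresses C-silylation.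

Step 2
Reactants: 3 (R)-(−)-carvone; 2 1-tert-butoxy-1-(trimethylsilyloxy)ethene
Product: 4 silyl enol ether (5α-CH2CO2tBu; 7β-isopropenyl; C9(OSiMe3)=C10)
Conditions: Tf2NH (2 mol %, forms Me3SiNTf2), CH2Cl2, −78 °C; Et3N quench
Reagents that add atoms: 2, 1-tert-butoxy-1-(trimethylsilyloxy)ethene, C=C(OC(C)(C)C)O[Si](C)(C)C
Why: Mukaiyama–Michael addition; the donor attacks C5 axially on the face opposite the C7 isopropenyl group (sets C5, chain α), and silyl transfer leaves the regiodefined C9–C10 enol ether.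

Step 3
Reactants: 4 silyl enol ether
Product: 5 hydroxymethyl ketone (C9=O; 10β-CH2OH; 10α-CH3; 5α-CH2CO2tBu; 7β-isopropenyl)
Conditions: aq. CH2O (37 %), Sc(OTf)3 (10 mol %), THF, rt
Reagents that add atoms: formaldehyde, C=O
Why: Mukaiyama aldol with formaldehyde (hydroxymethylation); the electrophile enters C10 anti to the neighbouring pseudoaxial 5α chain, so the quaternary centre forms with CH2OH β and CH3 α.

Step 4
Reactants: 5 hydroxymethyl ketone
Product: 7 enone alcohol (C9=O conjugated with C7=C8; 10β-CH2OH; 10α-CH3; 5α-CH2CO2tBu), via methoxy hydroperoxide 6 (not isolated)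
Conditions: O3, CH2Cl2/MeOH, −78 °C; then Cu(OAc)2·H2O, FeSO4·7H2O, MeOH/H2O, −20 °C → rt
Reagents that add atoms: none
Why: Ozonolysis in methanol gives the α-methoxy hydroperoxide, FeSO4 turns it into an alkoxy radical that loses methyl acetate by β-scission, and Cu(OAc)2 oxidises the C7 radical to the conjugated enone (Schreiber-type dealkenylation) without touching C5 or C10.

Step 5
Reactants: 7 enone alcohol
Product: 8 enone aldehyde (10β-CHO)
Conditions: Dess–Martin periodinane, CH2Cl2, rt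
Reagents that add atoms: none
Why: Dess–Martin oxidation of the neopentyl primary alcohol gives a non-enolisable β-keto aldehyde under neutral conditions, so no retro-aldol occurs.

Step 6
Reactants: 8 enone aldehyde
Product: 9 vinyl enone ester (10β-vinyl; 10α-CH3; 5α-CH2CO2tBu)
Conditions: Ph3PCH3Br, KN(SiMe3)2, THF, −78 → 0 °C
Reagents that add atoms: methyltriphenylphosphonium bromide (as its ylide), C[P+](c1ccccc1)(c1ccccc1)c1ccccc1.[Br-]
Why: Wittig methylenation; the aldehyde reacts far faster than the hindered conjugated ketone next to the quaternary carbon.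

Step 7
Reactants: 9 vinyl enone ester
Product: 10 vinyl enone acid (5α-CH2CO2H)
Conditions: CF3CO2H/CH2Cl2 (1:4), 0 °C → rt
Reagents that add atoms: none
Why: Acidolysis of the tert-butyl ester (loss of isobutene) frees the acid needed for lactonisation; enone and vinyl group are acid-stable.

Step 8
Reactants: 10 vinyl enone acid
Product: 12 β,γ-enone acid (C6=C7; C8H2; C9=O), via dipotassium dienolate 11 (not isolated)
Conditions: KOtBu (5 equiv), tBuOH/THF, rt; then cold 10 % aq. AcOH
Reagents that add atoms: none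
Why: Base-mediated deconjugation; with C10 quaternary only γ-deprotonation at C6 is possible, and kinetic α-protonation of the dienolate at C8 gives the β,γ-enone.

Step 9
Reactants: 12 β,γ-enone acid
Product: 14 lactone enone (cis-fused γ-lactone C15(=O)–O6α; C9=O conjugated with C7=C8; 10β-vinyl), via iodolactone 13 (not isolated)
Conditions: I2, NaHCO3, MeCN/H2O, 0 °C, dark; then DBU, THF, rt
Reagents that add atoms: none
Why: Iodolactonisation (anti addition; the tethered carboxylate can only close the cis-fused γ-lactone, which sets C6–O α, cis to the C5 chain) followed by E1cB loss of HI from the β-iodo ketone.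

Step 10
Reactants: 14 lactone enone; 2 1-tert-butoxy-1-(trimethylsilyloxy)ethene
Product: 16 keto lactone ester (7β-CH2CO2tBu; C9=O), via silyl enol ether 15 (not isolated)
Conditions: Tf2NH (2 mol %), CH2Cl2, −78 °C; then 1 M HCl, THF, 0 °C
Reagents that add atoms: 2, 1-tert-butoxy-1-(trimethylsilyloxy)ethene, C=C(OC(C)(C)C)O[Si](C)(C)C
Why: Mukaiyama–Michael addition (key fragment union, C7–C11); the donor adds to C7 from the convex β face, anti to the γ-oxygen and the cis-fused lactone, which sets C7, and acid work-up hydrolyses the silyl enol ether.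

Step 11
Reactants: 16 keto lactone ester
Product: 17 enol triflate (C9(OTf)=C8)
Conditions: KN(SiMe3)2 (1.05 equiv), THF, −78 °C; PhNTf2
Reagents that add atoms: N-phenylbis(trifluoromethanesulfonimide), O=S(=O)(N(c1ccccc1)S(=O)(=O)C(F)(F)F)C(F)(F)F
Why: Regiospecific enolisation (C10 is quaternary and the ketone is far more acidic than lactone or ester) and O-triflation give the enol triflate.

Step 12
Reactants: 17 enol triflate
Product: 18 cyclohexene lactone ester (C8=C9)
Conditions: Pd(OAc)2 (5 mol %), PPh3, HCO2H, Bu3N, DMF, 60 °C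
Reagents that add atoms: none
Why: Pd-catalysed formate hydrogenolysis of the enol triflate gives the C8=C9 alkene; lactone, ester and vinyl group are inert.

Step 13
Reactants: 18 cyclohexene lactone ester
Product: 20 diol (6α-OH; 5α-CH2CH2OH; 7β-CH2CO2tBu), via lactol 19 (not isolated)
Conditions: iBu2AlH (1.2 equiv), CH2Cl2, −78 °C; then MeOH, NaBH4, −78 → 0 °C
Reagents that add atoms: none
Why: Chemoselective hydride reduction; iBu2AlH at −78 °C reduces the γ-lactone to the lactol while the tert-butyl ester survives, and NaBH4 takes the lactol to the diol.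

Step 14
Reactants: 20 diol
Product: 21 primary silyl ether (15-OSiPh2tBu; 6α-OH free)
Conditions: tBuPh2SiCl, imidazole, CH2Cl2, 0 °C
Reagents that add atoms: tert-butylchlorodiphenylsilane, CC(C)(C)[Si](Cl)(c1ccccc1)c1ccccc1
Why: Selective silylation of the primary alcohol by the bulky chlorosilane leaves the hindered secondary 6-OH free.

Step 15
Reactants: 21 primary silyl ether
Product: 22 bis-silyl ether (6α-OSiEt3)
Conditions: Et3SiOTf, 2,6-lutidine, CH2Cl2, −78 → 0 °C
Reagents that add atoms: triethylsilyl trifluoromethanesulfonate, CC[Si](CC)(CC)OS(=O)(=O)C(F)(F)F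
Why: Silylation of the secondary alcohol protects O6 for the enolate chemistry that follows.

Step 16
Reactants: 22 bis-silyl ether
Product: 23 Mannich base (C11 bearing CH2NMe2 and CO2tBu; C11 epimers)
Conditions: LiN(iPr)2, THF, −78 °C; CH2=NMe2+ I−, −78 °C → rt
Reagents that add atoms: N,N-dimethylmethyleneiminium iodide (Eschenmoser's salt), C=[N+](C)C.[I-]
Why: Mannich reaction of the lithium ester enolate (the only acidic site) with Eschenmoser's salt introduces the future C13; the C11 configuration is inconsequential.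

Step 17
Reactants: 23 Mannich base
Product: 25 acrylate (C11=C13; CO2tBu; 6α-OSiEt3), via ammonium iodide 24 (not isolated)
Conditions: MeI, THF/MeOH, rt; then DBU, CH2Cl2, rt
Reagents that add atoms: none
Why: Exhaustive N-methylation and base-induced β-elimination (Hofmann-type) give the 2-substituted acrylate.

Step 18
Reactants: 25 acrylate
Product: 26 homoallylic alcohol (6α-OH; acrylate; 15-OSiPh2tBu)
Conditions: PPTS, MeOH, rt → 40 °C
Reagents that add atoms: none
Why: Mild acid-catalysed methanolysis removes the triethylsilyl ether selectively; the primary tert-butyldiphenylsilyl ether and the tert-butyl ester are stable.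

Step 19
Reactants: 26 homoallylic alcohol
Product: 27 8α,9α-epoxide
Conditions: VO(acac)2 (5 mol %), tBuOOH, PhMe, rt → 40 °C
Reagents that add atoms: tert-butyl hydroperoxide, CC(C)(C)OO
Why: Hydroxyl-directed epoxidation; the homoallylic 6α-OH delivers oxygen to the α face of C8=C9 (sets C8 and C9), while the electron-poor acrylate and the remote vinyl group do not react.

Step 20
Reactants: 27 8α,9α-epoxide; 28 angelic acid
Product: 29 6α-angelate epoxide
Conditions: 28, 2,4,6-Cl3C6H2COCl, Et3N, PhMe, rt; then 27, 80 °C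
Reagents that add atoms: 28, angelic acid, C/C=C(/C)C(=O)O
Why: Mixed-anhydride (Yamaguchi-type) esterification run without DMAP acylates O6 while keeping the Z geometry of the angeloyl group.

Step 21
Reactants: 29 6α-angelate epoxide
Product: 30 hydroxy α-methylene lactone (C12(=O)–O8β cis-fused; C11=C13; 9α-OH)
Conditions: CF3CO2H/CH2Cl2 (1:4), 0 °C → rt
Reagents that add atoms: none
Why: Acid-mediated epoxide opening with neighbouring-group participation; the C7 ester carbonyl attacks C8 (5-exo) from the β face with inversion and loses isobutene, giving the cis-fused lactone and the 9α-OH.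

Step 22
Reactants: 30 hydroxy α-methylene lactone; 31 (R)-2-methylbutanoic acid
Product: 32 diester (9α-O-(R)-2-methylbutanoyl; 6α-O-angeloyl; 15-OSiPh2tBu)
Conditions: 31, 2,4,6-Cl3C6H2COCl, Et3N, THF, rt; then 30, DMAP (cat.), PhMe, rt
Reagents that add atoms: 31, (R)-2-methylbutanoic acid, CC[C@@H](C)C(=O)O
Why: Yamaguchi esterification of the hindered 9α-OH through the mixed anhydride proceeds without racemising the acid's α-centre.

Step 23
Reactants: 32 diester
Product: 33 primary alcohol (C15–OH)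
Conditions: HF·pyridine, pyridine/THF, 0 °C → rt
Reagents that add atoms: none
Why: Buffered fluoride desilylation frees the primary alcohol without touching the esters or the α-methylene lactone.

Step 24
Reactants: 33 primary alcohol
Product: 34 aldehyde (C5–CH2–CHO)
Conditions: Dess–Martin periodinane, CH2Cl2, rt
Reagents that add atoms: none
Why: Dess–Martin oxidation gives the aldehyde under neutral conditions.

Step 25
Reactants: 34 aldehyde
Product: 36 CNP0295282.1 (target), via Mannich base 35 (not isolated)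
Conditions: CH2=NMe2+ I−, Et3N, CH2Cl2, rt
Reagents that add atoms: N,N-dimethylmethyleneiminium iodide (Eschenmoser's salt), C=[N+](C)C.[I-]
Why: Mannich α-methylenation of the aldehyde followed by amine-induced loss of dimethylamine installs the C4=C3 methylene of the 2-substituted acrolein.

## Compound list

1 | tert-butyl acetate | CC(=O)OC(C)(C)C | starting material
2 | 1-tert-butoxy-1-(trimethylsilyloxy)ethene | C=C(OC(C)(C)C)O[Si](C)(C)C | intermediate
3 | (R)-(−)-carvone, (5R)-2-methyl-5-(prop-1-en-2-yl)cyclohex-2-en-1-one | CC1=CC[C@@H](C(C)=C)CC1=O | starting material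
4 | tert-butyl 2-[(1S,5R)-2-methyl-5-(prop-1-en-2-yl)-3-(trimethylsilyloxy)cyclohex-2-en-1-yl]acetate (5α-CH2CO2tBu, 7β-isopropenyl) | CC1=C(O[Si](C)(C)C)C[C@H](C(C)=C)C[C@H]1CC(=O)OC(C)(C)C | intermediate
5 | tert-butyl 2-[2-(hydroxymethyl)-2-methyl-3-oxo-5-(prop-1-en-2-yl)cyclohexyl]acetate (10β-CH2OH, 10α-CH3, 5α-CH2CO2tBu, 7β-isopropenyl) | OC[C@@]1(C)[C@H](CC(=O)OC(C)(C)C)C[C@@H](C(C)=C)CC1=O | intermediate
6 | methoxy hydroperoxide of 5 (7β-C(CH3)(OCH3)OOH in place of isopropenyl) | OC[C@@]1(C)[C@H](CC(=O)OC(C)(C)C)C[C@@H](C(C)(OC)OO)CC1=O | intermediate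
7 | tert-butyl 2-[6-(hydroxymethyl)-6-methyl-5-oxocyclohex-3-en-1-yl]acetate (10β-CH2OH, 10α-CH3, 5α-CH2CO2tBu) | OC[C@@]1(C)[C@H](CC(=O)OC(C)(C)C)CC=CC1=O | intermediate
8 | tert-butyl 2-(6-formyl-6-methyl-5-oxocyclohex-3-en-1-yl)acetate (10β-CHO) | O=C[C@@]1(C)[C@H](CC(=O)OC(C)(C)C)CC=CC1=O | intermediate
9 | tert-butyl 2-(6-ethenyl-6-methyl-5-oxocyclohex-3-en-1-yl)acetate (10β-vinyl, 10α-CH3, 5α-CH2CO2tBu) | C=C[C@@]1(C)[C@H](CC(=O)OC(C)(C)C)CC=CC1=O | intermediate
10 | 2-(6-ethenyl-6-methyl-5-oxocyclohex-3-en-1-yl)acetic acid (same configuration as 9) | C=C[C@@]1(C)[C@H](CC(=O)O)CC=CC1=O | intermediate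
11 | dipotassium dienolate carboxylate of 10 (C9–O−, C8=C9, C6=C7) | [K+].[K+].C=C[C@@]1(C)[C@H](CC(=O)[O-])C=CC=C1[O-] | intermediate
12 | 2-(6-ethenyl-6-methyl-5-oxocyclohex-2-en-1-yl)acetic acid (C6=C7, C9=O) | C=C[C@@]1(C)[C@H](CC(=O)O)C=CCC1=O | intermediate
13 | 4-ethenyl-7-iodo-4-methylhexahydro-1-benzofuran-2,5-dione (cis-fused lactone, O6α, 7β-I) | C=C[C@@]1(C)[C@@H]2CC(=O)O[C@@H]2[C@@H](I)CC1=O | intermediate
14 | 4-ethenyl-4-methyl-3,3a,4,7a-tetrahydro-1-benzofuran-2,5-dione (cis-fused lactone, O6α; C7=C8; 10β-vinyl) | C=C[C@@]1(C)[C@@H]2CC(=O)O[C@@H]2C=CC1=O | intermediate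
15 | trimethylsilyl enol ether of 16 (C9(OSiMe3)=C8) | C=C[C@@]1(C)[C@@H]2CC(=O)O[C@@H]2[C@@H](CC(=O)OC(C)(C)C)C=C1O[Si](C)(C)C | intermediate
16 | tert-butyl 2-(4-ethenyl-4-methyl-2,5-dioxooctahydro-1-benzofuran-7-yl)acetate (7β-CH2CO2tBu) | C=C[C@@]1(C)[C@@H]2CC(=O)O[C@@H]2[C@@H](CC(=O)OC(C)(C)C)CC1=O | intermediate
17 | enol triflate of 16 (C9(OSO2CF3)=C8) | C=C[C@@]1(C)[C@@H]2CC(=O)O[C@@H]2[C@@H](CC(=O)OC(C)(C)C)C=C1OS(=O)(=O)C(F)(F)F | intermediate
18 | tert-butyl 2-(4-ethenyl-4-methyl-2-oxo-2,3,3a,4,7,7a-hexahydro-1-benzofuran-7-yl)acetate (C8=C9) | C=C[C@@]1(C)[C@@H]2CC(=O)O[C@@H]2[C@@H](CC(=O)OC(C)(C)C)C=C1 | intermediate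
19 | lactol of 18 (C15 hemiacetal, anomers) | C=C[C@@]1(C)[C@@H]2CC(O)O[C@@H]2[C@@H](CC(=O)OC(C)(C)C)C=C1 | intermediate
20 | tert-butyl 2-[4-ethenyl-6-hydroxy-5-(2-hydroxyethyl)-4-methylcyclohex-2-en-1-yl]acetate (6α-OH, 5α-CH2CH2OH, 7β-CH2CO2tBu) | C=C[C@@]1(C)[C@H](CCO)[C@H](O)[C@@H](CC(=O)OC(C)(C)C)C=C1 | intermediate
21 | 15-O-tert-butyldiphenylsilyl ether of 20 | C=C[C@@]1(C)[C@H](CCO[Si](c2ccccc2)(c2ccccc2)C(C)(C)C)[C@H](O)[C@@H](CC(=O)OC(C)(C)C)C=C1 | intermediate
22 | 6-O-triethylsilyl ether of 21 | C=C[C@@]1(C)[C@H](CCO[Si](c2ccccc2)(c2ccccc2)C(C)(C)C)[C@H](O[Si](CC)(CC)CC)[C@@H](CC(=O)OC(C)(C)C)C=C1 | intermediate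
23 | Mannich base of 22 (C11 bearing CH2N(CH3)2, C11 epimers) | C=C[C@@]1(C)[C@H](CCO[Si](c2ccccc2)(c2ccccc2)C(C)(C)C)[C@H](O[Si](CC)(CC)CC)[C@@H](C(CN(C)C)C(=O)OC(C)(C)C)C=C1 | intermediate
24 | trimethylammonium iodide of 23 | C=C[C@@]1(C)[C@H](CCO[Si](c2ccccc2)(c2ccccc2)C(C)(C)C)[C@H](O[Si](CC)(CC)CC)[C@@H](C(C[N+](C)(C)C)C(=O)OC(C)(C)C)C=C1.[I-] | intermediate
25 | tert-butyl acrylate (C11=C13) with 6α-OSiEt3 and 15-OSiPh2tBu | C=C[C@@]1(C)[C@H](CCO[Si](c2ccccc2)(c2ccccc2)C(C)(C)C)[C@H](O[Si](CC)(CC)CC)[C@@H](C(=C)C(=O)OC(C)(C)C)C=C1 | intermediate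
26 | 6α-alcohol of 25 | C=C[C@@]1(C)[C@H](CCO[Si](c2ccccc2)(c2ccccc2)C(C)(C)C)[C@H](O)[C@@H](C(=C)C(=O)OC(C)(C)C)C=C1 | intermediate
27 | 8α,9α-epoxide of 26 | C=C[C@@]1(C)[C@H](CCO[Si](c3ccccc3)(c3ccccc3)C(C)(C)C)[C@H](O)[C@@H](C(=C)C(=O)OC(C)(C)C)[C@@H]2O[C@H]12 | intermediate
28 | angelic acid, (Z)-2-methylbut-2-enoic acid | C/C=C(/C)C(=O)O | starting material
29 | 6α-angelate of 27 | C=C[C@@]1(C)[C@H](CCO[Si](c3ccccc3)(c3ccccc3)C(C)(C)C)[C@H](OC(=O)/C(C)=C\C)[C@@H](C(=C)C(=O)OC(C)(C)C)[C@@H]2O[C@H]12 | intermediate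
30 | 12,8β-olide with C11=C13, 9α-OH, 6α-O-angeloyl, 15-OSiPh2tBu | C=C[C@@]1(C)[C@H](CCO[Si](c3ccccc3)(c3ccccc3)C(C)(C)C)[C@H](OC(=O)/C(C)=C\C)[C@H]2C(=C)C(=O)O[C@H]2[C@@H]1O | intermediate
31 | (R)-2-methylbutanoic acid | CC[C@@H](C)C(=O)O | starting material
32 | 9α-O-[(R)-2-methylbutanoyl] ester of 30 | C=C[C@@]1(C)[C@H](CCO[Si](c3ccccc3)(c3ccccc3)C(C)(C)C)[C@H](OC(=O)/C(C)=C\C)[C@H]2C(=C)C(=O)O[C@H]2[C@@H]1OC(=O)[C@H](C)CC | intermediate
33 | C15 primary alcohol (5α-CH2CH2OH) | C=C[C@@]1(C)[C@H](CCO)[C@H](OC(=O)/C(C)=C\C)[C@H]2C(=C)C(=O)O[C@H]2[C@@H]1OC(=O)[C@H](C)CC | intermediate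
34 | C15 aldehyde (5α-CH2CHO) | C=C[C@@]1(C)[C@H](CC=O)[C@H](OC(=O)/C(C)=C\C)[C@H]2C(=C)C(=O)O[C@H]2[C@@H]1OC(=O)[C@H](C)CC | intermediate
35 | Mannich base of 34 (C4 bearing CH2N(CH3)2) | C=C[C@@]1(C)[C@H](C(CN(C)C)C=O)[C@H](OC(=O)/C(C)=C\C)[C@H]2C(=C)C(=O)O[C@H]2[C@@H]1OC(=O)[C@H](C)CC | intermediate
36 | CNP0295282.1: (5R,6S,7R,8R,9R,10S)-6-angeloyloxy-9-[(2R)-2-methylbutanoyloxy]-15-oxoelema-1,3,11(13)-trien-12,8-olide | C=C[C@@]1(C)[C@H](C(=C)C=O)[C@H](OC(=O)/C(C)=C\C)[C@H]2C(=C)C(=O)O[C@H]2[C@@H]1OC(=O)[C@H](C)CC | target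

## Step count and risks

Total steps: 25. Longest linear sequence: 25 steps (1 → 36; 24 steps counted from carvone 3).

Most likely to fail, first: step 4 (radical dealkenylation in the presence of a free β-hydroxy ketone; alkene regiochemistry). The fallback sets out from 5. Ozonolysis in methanol followed by FeSO4·7H2O and benzenethiol (hydrogen-atom transfer instead of copper oxidation) gives the dealkenylated hydroxy ketone F1. Me3SiOTf/Et3N then gives its bis(trimethylsilyl) derivative F2, whose enol ether can only form towards C8. Saegusa–Ito dehydrogenation with Pd(OAc)2 in MeCN and mild acid work-up return the route at 7.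

Second: step 8 (the β,γ-enone can revert to the conjugated isomer before it is trapped in step 9). The fallback sets out from 10. tBuMe2SiOTf/Et3N gives the silyl dienol ether silyl ester F3. NBS brominates the γ-carbon C6 anti to the C5 chain and, after aqueous work-up, gives the 6β-bromo enone acid F4. K2CO3 in DMF closes the lactone by intramolecular SN2 displacement with inversion, so the route is rejoined at 14 without passing through 12 or 13.

Third: step 20 (acylation of a hindered secondary alcohol with an acid prone to Z→E isomerisation). The fallback sets out from 27. Esterification with 2-[bis(2,2,2-trifluoroethoxy)phosphoryl]propanoic acid (DIC, DMAP) gives the phosphonate ester F5. Still–Gennari olefination with acetaldehyde (KN(SiMe3)2, 18-crown-6, THF, −78 °C) builds the Z-2-methylbut-2-enoate on the molecule and returns the route at 29.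

Further compounds

F1 | step 4 | tert-butyl 2-[2-(hydroxymethyl)-2-methyl-3-oxocyclohexyl]acetate (10β-CH2OH, 5α-CH2CO2tBu) | OC[C@@]1(C)[C@H](CC(=O)OC(C)(C)C)CCCC1=O
F2 | step 4 | bis(trimethylsilyl) derivative of F1 (C9(OSiMe3)=C8 enol ether, CH2OSiMe3) | C[Si](C)(C)OC[C@@]1(C)[C@H](CC(=O)OC(C)(C)C)CCC=C1O[Si](C)(C)C
F3 | step 8 | tert-butyldimethylsilyl ester, tert-butyldimethylsilyl dienol ether of 10 | C=C[C@@]1(C)[C@H](CC(=O)O[Si](C)(C)C(C)(C)C)C=CC=C1O[Si](C)(C)C(C)(C)C
F4 | step 8 | 2-(2β-bromo-6-ethenyl-6-methyl-5-oxocyclohex-3-en-1-yl)acetic acid (6β-Br, trans to the C5 chain) | C=C[C@@]1(C)[C@H](CC(=O)O)[C@@H](Br)C=CC1=O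
F5 | step 20 | 6α-O-{2-[bis(2,2,2-trifluoroethoxy)phosphoryl]propanoyl} ester of 27 | C=C[C@@]1(C)[C@H](CCO[Si](c3ccccc3)(c3ccccc3)C(C)(C)C)[C@H](OC(=O)C(C)P(=O)(OCC(F)(F)F)OCC(F)(F)F)[C@@H](C(=C)C(=O)OC(C)(C)C)[C@@H]2O[C@H]12
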